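**Strategy.** The 4-methylfuran ring is not carried through the synthesis but made late from an acyclic 2-methylalk-3-yne-1,2-diol. In one silver-catalysed operation the primary hydroxyl closes O1–C2 onto the alkyne carbon bearing the allylic CH2, and loss of the tertiary hydroxyl aromatises the ring. The CH2OH supplies O1 and C5, the methyl carbinol C4, the alkyne C3 and C2, so the 2,4-pattern and the unconjugated furan–CH2–C(Me)=CH link are fixed by connectivity. The precursor is a silyl-protected (R)-alkynediol whose vinyl/methyl quaternary centre comes from an enantioselective copper-catalysed SN2′ alkylation. The resorcinol ketone is attached afterwards through the aldehyde.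

Key step: step 9

Remark: the sense of induction of the chiral carbene–copper catalyst in step 4 is assumed to follow the ligand enantiomer, and the enantiomer that gives the (R) centre is the one meant; the carbinol carbon of 13 and 14 is left uncontrolled on purpose, since step 9 makes it sp2.

**Step 1**
Reactants: 1 but-3-yn-1-ol
Product: 2 tert-butyl(but-3-yn-1-yloxy)diphenylsilane
Conditions: TBDPSCl, imidazole, CH2Cl2, 0 °C to rt
Reagents that add atoms: tert-butyl(chloro)diphenylsilane, CC(C)(C)[Si](Cl)(c1ccccc1)c1ccccc1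
Why: Imidazole-promoted silyl ether formation on a primary alcohol is chemoselective, and the bulky silyl group should withstand the organometallic, oxidative and basic steps up to step 10.

**Step 2**
Reactants: 2 tert-butyl(but-3-yn-1-yloxy)diphenylsilane
Product: 5 (E)-5-(tert-butyldiphenylsilyloxy)-3-methylpent-2-en-1-ol, via alkenyldimethylalane 3 (not isolated), via lithium alkenylaluminate 4 (not isolated)
Conditions: Me3Al, Cp2ZrCl2 (25 mol%), CH2Cl2, 0 °C to rt; n-BuLi, THF/hexane, −78 to 0 °C; (CH2O)n, rt
Reagents that add atoms: trimethylaluminium, C[Al](C)C; paraformaldehyde (formaldehyde unit), C=O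
Why: Negishi zirconium-catalysed carboalumination adds methyl and aluminium syn across the terminal alkyne with methyl on the internal carbon, so hydroxymethylation of the derived aluminate with formaldehyde should give the trisubstituted alkene as the (E) isomer only.

**Step 3**
Reactants: 5 (E)-5-(tert-butyldiphenylsilyloxy)-3-methylpent-2-en-1-ol
Product: 6 (E)-tert-butyl[(5-chloro-3-methylpent-3-en-1-yl)oxy]diphenylsilane
Conditions: NCS, Me2S, CH2Cl2, −20 to 0 °C
Reagents that add atoms: N-chlorosuccinimide, O=C1CCC(=O)N1Cl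
Why: Corey–Kim chlorination displaces the alkoxysulfonium ion of a primary allylic alcohol by chloride in an SN2 manner, without allylic transposition or loss of alkene geometry.

**Step 4**
Reactants: 6 (E)-tert-butyl[(5-chloro-3-methylpent-3-en-1-yl)oxy]diphenylsilane; 7 4-methylpenta-1,3-diene
Product: 9 (R)-tert-butyl[(3-ethenyl-3,7-dimethyloct-6-en-1-yl)oxy]diphenylsilane, via homoprenyl-9-BBN 8 (not isolated)
Conditions: 7, 9-BBN dimer, THF, 60 °C; then 6, CuOTf·(toluene)0.5 (10 mol%), chiral naphthol-bearing imidazolinium salt (12 mol%), KOMe, THF, rt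
Reagents that add atoms: none
Why: Regioselective hydroboration of the monosubstituted alkene of the diene gives the primary alkylborane, whose methoxide-activated alkyl group is passed to a chiral carbene–copper centre and delivered to the γ-carbon of the (E)-allylic chloride in a copper-catalysed enantioselective SN2′ allylic alkylation (allyl–alkyl coupling with an alkylborane), the ligand selecting the alkene face so that the all-carbon quaternary centre should form as (R).

**Step 5**
Reactants: 9 (R)-tert-butyl[(3-ethenyl-3,7-dimethyloct-6-en-1-yl)oxy]diphenylsilane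
Product: 10 (2E,6R)-8-(tert-butyldiphenylsilyloxy)-6-ethenyl-2,6-dimethyloct-2-en-1-ol
Conditions: SeO2 (cat.), t-BuOOH, salicylic acid (cat.), CH2Cl2, rt
Reagents that add atoms: tert-butyl hydroperoxide (stoichiometric oxygen source), CC(C)(C)OO; selenium dioxide (catalytic oxygen carrier), O=[Se]=O
Why: Riley allylic oxidation (ene reaction, then [2,3]-sigmatropic shift) attacks the (E)-methyl of the gem-dimethyl alkene, while the vinyl group has no allylic hydrogen and should stay untouched.

**Step 6**
Reactants: 10 (2E,6R)-8-(tert-butyldiphenylsilyloxy)-6-ethenyl-2,6-dimethyloct-2-en-1-ol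
Product: 11 (R,E)-[(8-bromo-3-ethenyl-3,7-dimethyloct-6-en-1-yl)oxy](tert-butyl)diphenylsilane
Conditions: CBr4, PPh3, CH2Cl2, 0 °C
Reagents that add atoms: tetrabromomethane, BrC(Br)(Br)Br
Why: The Appel reaction converts the primary allylic alcohol to the bromide under neutral conditions, which should preserve the (E) geometry and the silyl ether.

**Step 7**
Reactants: 12 hydroxyacetone
Product: 13 2-methylbut-3-yne-1,2-diol (racemic)
Conditions: HC≡CMgBr (2.5 equiv), THF, 0 °C to rt
Reagents that add atoms: ethynylmagnesium bromide, C#C[Mg]Br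
Why: Grignard addition to the ketone, with the first equivalent consumed by the hydroxyl, gives the tertiary propargylic diol, and the racemate suffices because this carbon becomes sp2 in step 9.

**Step 8**
Reactants: 11 (R,E)-[(8-bromo-3-ethenyl-3,7-dimethyloct-6-en-1-yl)oxy](tert-butyl)diphenylsilane; 13 2-methylbut-3-yne-1,2-diol
Product: 14 (6E,10R)-12-(tert-butyldiphenylsilyloxy)-10-ethenyl-2,6,10-trimethyldodec-6-en-3-yne-1,2-diol (both C2 epimers)
Conditions: CuI (20 mol%), NaI (20 mol%), K2CO3, DMF, rt
Reagents that add atoms: none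
Why: Copper-catalysed allylation of a terminal alkyne under carbonate base, with in situ Finkelstein activation of the bromide, should couple the copper acetylide at the unhindered α-carbon to give the skipped 1,4-enyne; it tolerates free hydroxyls and uses no strong base that could move the alkyne or the alkene into conjugation.

**Step 9**
Reactants: 14 (6E,10R)-12-(tert-butyldiphenylsilyloxy)-10-ethenyl-2,6,10-trimethyldodec-6-en-3-yne-1,2-diol
Product: 16 tert-butyl{[(3R,6E)-3-ethenyl-3,7-dimethyl-8-(4-methylfuran-2-yl)oct-6-en-1-yl]oxy}diphenylsilane, via hydroxydihydrofuran 15 (not isolated)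
Conditions: AgNO3 on silica gel (10 mol%), CH2Cl2, rt, dark
Reagents that add atoms: none
Why: Monovalent silver coordinates the alkyne, the primary hydroxyl oxygen attacks the distal alkyne carbon anti to the metal, protodemetalation gives hydroxydihydrofuran 15, and loss of the tertiary hydroxyl together with a C5 hydrogen aromatises it. The closest known reaction type is the cyclodehydration of 3-alkyne-1,2-diols to furans on AgNO3-impregnated silica or with cationic monovalent gold complexes. The one ring formed, the furan (O1, C2–C5), closes in the 5-endo-dig mode through the new O1–C2 bond. No stereocentre is created: the carbinol carbon becomes sp2, so both epimers of 14 converge, and the (R) quaternary centre and the (E)-alkene are remote and not involved. The step needs attack by the primary and not the tertiary oxygen and the 2,4- and not another substitution pattern; both are secured by the chain, because only the primary oxygen can reach the distal carbon in a five-membered ring, the carbon bearing the allylic CH2 must become C2 and the methyl carbinol must become C4. The CH2 between furan and alkene is saturated throughout, so the (E)-alkene has no path into conjugation.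

**Step 10**
Reactants: 16 tert-butyl{[(3R,6E)-3-ethenyl-3,7-dimethyl-8-(4-methylfuran-2-yl)oct-6-en-1-yl]oxy}diphenylsilane
Product: 17 (3R,6E)-3-ethenyl-3,7-dimethyl-8-(4-methylfuran-2-yl)oct-6-en-1-ol
Conditions: Bu4NF, THF, 0 °C to rt
Reagents that add atoms: none
Why: Fluoride-induced desilylation cleaves the Si–O bond under non-acidic conditions that the furan and the skipped diene should tolerate.

**Step 11**
Reactants: 17 (3R,6E)-3-ethenyl-3,7-dimethyl-8-(4-methylfuran-2-yl)oct-6-en-1-ol
Product: 18 (3R,6E)-3-ethenyl-3,7-dimethyl-8-(4-methylfuran-2-yl)oct-6-enal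
Conditions: Dess–Martin periodinane, NaHCO3, CH2Cl2, 0 °C to rt
Reagents that add atoms: none
Why: Buffered Dess–Martin oxidation takes the primary alcohol to the aldehyde without acid or over-oxidation, and the quaternary β-carbon cannot epimerise.

**Step 12**
Reactants: 19 4-bromoresorcinol
Product: 20 1-bromo-2,4-bis(methoxymethoxy)benzene
Conditions: MOMCl, i-Pr2NEt, CH2Cl2, 0 °C to rt
Reagents that add atoms: chloromethyl methyl ether, COCCl
Why: Williamson-type O-alkylation of both phenols gives the bis-acetal, which masks the acidic hydroxyls and should stabilise the derived aryllithium by chelation.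

**Step 13**
Reactants: 18 (3R,6E)-3-ethenyl-3,7-dimethyl-8-(4-methylfuran-2-yl)oct-6-enal; 20 1-bromo-2,4-bis(methoxymethoxy)benzene
Product: 22 (3R,6E)-1-[2,4-bis(methoxymethoxy)phenyl]-3-ethenyl-3,7-dimethyl-8-(4-methylfuran-2-yl)oct-6-en-1-ol (both C1 epimers), via aryllithium 21 (not isolated)
Conditions: 20, n-BuLi, THF, −78 °C; then 18, −78 °C
Reagents that add atoms: none
Why: Bromine–lithium exchange gives the ortho-chelated aryllithium, which should add 1,2 to the aldehyde; the new carbinol centre forms unselectively and is erased by the oxidation in step 14.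

**Step 14**
Reactants: 22 (3R,6E)-1-[2,4-bis(methoxymethoxy)phenyl]-3-ethenyl-3,7-dimethyl-8-(4-methylfuran-2-yl)oct-6-en-1-ol
Product: 23 (3R,6E)-1-[2,4-bis(methoxymethoxy)phenyl]-3-ethenyl-3,7-dimethyl-8-(4-methylfuran-2-yl)oct-6-en-1-one
Conditions: Dess–Martin periodinane, NaHCO3, CH2Cl2, 0 °C to rt
Reagents that add atoms: none
Why: Dess–Martin oxidation of the benzylic secondary alcohol should give the aryl ketone under buffered conditions and merges both carbinol epimers.

**Step 15**
Reactants: 23 (3R,6E)-1-[2,4-bis(methoxymethoxy)phenyl]-3-ethenyl-3,7-dimethyl-8-(4-methylfuran-2-yl)oct-6-en-1-one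
Product: 24 (3R,6E)-1-(2,4-dihydroxyphenyl)-3-ethenyl-3,7-dimethyl-8-(4-methylfuran-2-yl)oct-6-en-1-one
Conditions: aq. HCl (1 M), MeOH, rt to 40 °C
Reagents that add atoms: none
Why: Acid-catalysed acetal exchange with methanol removes both aryl methoxymethyl ethers, which cleave readily because the phenols are conjugated to the ketone, and dilute acid near room temperature should leave the furan, the alkenes and the quaternary centre intact.

**Compound list**
1 | but-3-yn-1-ol | C#CCCO | starting material
2 | tert-butyl(but-3-yn-1-yloxy)diphenylsilane | C#CCCO[Si](c1ccccc1)(c1ccccc1)C(C)(C)C | intermediate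
3 | (E)-[4-(tert-butyldiphenylsilyloxy)-2-methylbut-1-en-1-yl]dimethylalane | C[Al](C)/C=C(\C)CCO[Si](c1ccccc1)(c1ccccc1)C(C)(C)C | intermediate
4 | lithium (E)-butyl[4-(tert-butyldiphenylsilyloxy)-2-methylbut-1-en-1-yl]dimethylaluminate | [Li+].CCCC[Al-](C)(C)/C=C(\C)CCO[Si](c1ccccc1)(c1ccccc1)C(C)(C)C | intermediate
5 | (E)-5-(tert-butyldiphenylsilyloxy)-3-methylpent-2-en-1-ol | OC/C=C(\C)CCO[Si](c1ccccc1)(c1ccccc1)C(C)(C)C | intermediate
6 | (E)-tert-butyl[(5-chloro-3-methylpent-3-en-1-yl)oxy]diphenylsilane | ClC/C=C(\C)CCO[Si](c1ccccc1)(c1ccccc1)C(C)(C)C | intermediate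
7 | 4-methylpenta-1,3-diene | CC(C)=CC=C | starting material
8 | 9-(4-methylpent-3-en-1-yl)-9-borabicyclo[3.3.1]nonane | CC(C)=CCCB1C2CCCC1CCC2 | intermediate
9 | (R)-tert-butyl[(3-ethenyl-3,7-dimethyloct-6-en-1-yl)oxy]diphenylsilane | C=C[C@](C)(CCC=C(C)C)CCO[Si](c1ccccc1)(c1ccccc1)C(C)(C)C | intermediate
10 | (2E,6R)-8-(tert-butyldiphenylsilyloxy)-6-ethenyl-2,6-dimethyloct-2-en-1-ol | C=C[C@](C)(CC/C=C(\C)CO)CCO[Si](c1ccccc1)(c1ccccc1)C(C)(C)C | intermediate
11 | (R,E)-[(8-bromo-3-ethenyl-3,7-dimethyloct-6-en-1-yl)oxy](tert-butyl)diphenylsilane | C=C[C@](C)(CC/C=C(\C)CBr)CCO[Si](c1ccccc1)(c1ccccc1)C(C)(C)C | intermediate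
12 | hydroxyacetone | CC(=O)CO | starting material
13 | 2-methylbut-3-yne-1,2-diol (racemic) | C#CC(C)(O)CO | intermediate
14 | (6E,10R)-12-(tert-butyldiphenylsilyloxy)-10-ethenyl-2,6,10-trimethyldodec-6-en-3-yne-1,2-diol (both C2 epimers) | C=C[C@](C)(CC/C=C(\C)CC#CC(C)(O)CO)CCO[Si](c1ccccc1)(c1ccccc1)C(C)(C)C | intermediate
15 | 5-[(2E,6R)-8-(tert-butyldiphenylsilyloxy)-6-ethenyl-2,6-dimethyloct-2-en-1-yl]-3-methyl-2,3-dihydrofuran-3-ol (both C3 epimers) | C=C[C@](C)(CC/C=C(\C)CC1=CC(C)(O)CO1)CCO[Si](c1ccccc1)(c1ccccc1)C(C)(C)C | intermediate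
16 | tert-butyl{[(3R,6E)-3-ethenyl-3,7-dimethyl-8-(4-methylfuran-2-yl)oct-6-en-1-yl]oxy}diphenylsilane | C=C[C@](C)(CC/C=C(\C)Cc1cc(C)co1)CCO[Si](c1ccccc1)(c1ccccc1)C(C)(C)C | intermediate
17 | (3R,6E)-3-ethenyl-3,7-dimethyl-8-(4-methylfuran-2-yl)oct-6-en-1-ol | C=C[C@](C)(CC/C=C(\C)Cc1cc(C)co1)CCO | intermediate
18 | (3R,6E)-3-ethenyl-3,7-dimethyl-8-(4-methylfuran-2-yl)oct-6-enal | C=C[C@](C)(CC/C=C(\C)Cc1cc(C)co1)CC=O | intermediate
19 | 4-bromoresorcinol | Oc1ccc(Br)c(O)c1 | starting material
20 | 1-bromo-2,4-bis(methoxymethoxy)benzene | COCOc1ccc(Br)c(OCOC)c1 | intermediate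
21 | [2,4-bis(methoxymethoxy)phenyl]lithium | [Li]c1ccc(OCOC)cc1OCOC | intermediate
22 | (3R,6E)-1-[2,4-bis(methoxymethoxy)phenyl]-3-ethenyl-3,7-dimethyl-8-(4-methylfuran-2-yl)oct-6-en-1-ol (both C1 epimers) | C=C[C@](C)(CC/C=C(\C)Cc1cc(C)co1)CC(O)c1ccc(OCOC)cc1OCOC | intermediate
23 | (3R,6E)-1-[2,4-bis(methoxymethoxy)phenyl]-3-ethenyl-3,7-dimethyl-8-(4-methylfuran-2-yl)oct-6-en-1-one | C=C[C@](C)(CC/C=C(\C)Cc1cc(C)co1)CC(=O)c1ccc(OCOC)cc1OCOC | intermediate
24 | (3R,6E)-1-(2,4-dihydroxyphenyl)-3-ethenyl-3,7-dimethyl-8-(4-methylfuran-2-yl)oct-6-en-1-one | C=C[C@](C)(CC/C=C(\C)Cc1cc(C)co1)CC(=O)c1ccc(O)cc1O | target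

**Step count.** Total: 15 steps. Longest linear sequence: 13 steps (steps 1–6, 8–11 and 13–15, from but-3-yn-1-ol); steps 7 and 12 are single-step side branches.

**Steps most likely to fail**

1. Step 4. The alkyl transfer from copper may not discriminate well enough between the two faces of an alkene whose γ-substituents are methyl and silyloxyethyl, or some coupling may occur at the α-carbon to give the linear isomer. The fallback sets out from chloride 6 and replaces the borane by a hard nucleophile from a different starting material. 5-Bromo-2-methylpent-2-ene and Mg in Et2O give 4-methylpent-3-enylmagnesium bromide F1. F1 is added slowly at −78 °C in CH2Cl2 to 6 in the presence of catalytic copper thiophene-2-carboxylate (monovalent copper) and a chiral binaphthol-derived phosphoramidite ligand. This Grignard-based copper-catalysed asymmetric allylic alkylation should come back to the route at 9.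

2. Step 8. The unprotected 1,2-diol may chelate copper and stall acetylide transfer, or the allylic bromide may be consumed by O-allylation before C–C coupling. The fallback sets out from bromide 11 and builds the diol at the carbinol carbon instead. Ethynylmagnesium bromide with catalytic CuCl in THF should give the terminal skipped enyne tert-butyl{[(3R,6E)-3-ethenyl-3,7-dimethyldec-6-en-9-yn-1-yl]oxy}diphenylsilane F2. Deprotonation with n-BuLi at −78 °C gives the lithium acetylide of the enyne F3, which is added to purchased 1-(tert-butyldimethylsilyloxy)propan-2-one to give the mono-TBS-protected alkynediol F4. PPTS in MeOH should then remove the primary TBS ether while the far more acid-stable TBDPS ether stays, and the route is rejoined at 14.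

3. Step 15. Protonation of the electron-rich 2,4-dialkylfuran may compete with acetal cleavage and lead to ring opening or oligomerisation before both ethers are gone. The fallback sets out from aldehyde 18 and 4-bromoresorcinol 19 and uses phenol protection that is removed without acid. 19 is bis-allylated (allyl bromide, K2CO3, acetone) to 2,4-bis(allyloxy)-1-bromobenzene F5. Bromine–lithium exchange with n-BuLi at −78 °C gives [2,4-bis(allyloxy)phenyl]lithium F6, which adds to 18 to give the bis(allyl ether) carbinol F7. Buffered Dess–Martin oxidation gives the bis(allyl ether) ketone F8. Pd(PPh3)4 (zerovalent palladium, catalytic) with morpholine in THF at rt should transfer both allyl groups to the amine under neutral conditions and arrive directly at 24.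

**Further compounds**
F1 | step 4 | 4-methylpent-3-enylmagnesium bromide | CC(C)=CCC[Mg]Br
F2 | step 8 | tert-butyl{[(3R,6E)-3-ethenyl-3,7-dimethyldec-6-en-9-yn-1-yl]oxy}diphenylsilane | C=C[C@](C)(CC/C=C(\C)CC#C)CCO[Si](c1ccccc1)(c1ccccc1)C(C)(C)C
F3 | step 8 | lithium acetylide of the enyne, {(4E,8R)-10-(tert-butyldiphenylsilyloxy)-8-ethenyl-4,8-dimethyldec-4-en-1-yn-1-yl}lithium | C=C[C@](C)(CC/C=C(\C)CC#C[Li])CCO[Si](c1ccccc1)(c1ccccc1)C(C)(C)C
F4 | step 8 | (6E,10R)-1-(tert-butyldimethylsilyloxy)-12-(tert-butyldiphenylsilyloxy)-10-ethenyl-2,6,10-trimethyldodec-6-en-3-yn-2-ol (both C2 epimers) | C=C[C@](C)(CC/C=C(\C)CC#CC(C)(O)CO[Si](C)(C)C(C)(C)C)CCO[Si](c1ccccc1)(c1ccccc1)C(C)(C)C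
F5 | step 15 | 2,4-bis(allyloxy)-1-bromobenzene | C=CCOc1ccc(Br)c(OCC=C)c1
F6 | step 15 | [2,4-bis(allyloxy)phenyl]lithium | [Li]c1ccc(OCC=C)cc1OCC=C
F7 | step 15 | (3R,6E)-1-[2,4-bis(allyloxy)phenyl]-3-ethenyl-3,7-dimethyl-8-(4-methylfuran-2-yl)oct-6-en-1-ol (both C1 epimers) | C=C[C@](C)(CC/C=C(\C)Cc1cc(C)co1)CC(O)c1ccc(OCC=C)cc1OCC=C
F8 | step 15 | (3R,6E)-1-[2,4-bis(allyloxy)phenyl]-3-ethenyl-3,7-dimethyl-8-(4-methylfuran-2-yl)oct-6-en-1-one | C=C[C@](C)(CC/C=C(\C)Cc1cc(C)co1)CC(=O)c1ccc(OCC=C)cc1OCC=C
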